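**Retrosynthetic overview**
- 27 ⇐ 25 ⇐ 24 ⇐ 23: the trans-diequatorial C2–Cl/C3–Br pair comes from the top-face C2–C3 epoxide of (6R,10S)-10-bromo-β-chamigrene. Br⁻ opens it at tertiary C3 with inversion, then OH→Cl at C2 goes with retention.
- 23 ⇐ 19: the C15 methyl comes from cross-coupling on the C2=C3 enol triflate. C6 becomes stereogenic in a strain-driven, thermodynamic enolisation of the symmetric ring-A ketone.
- 19 ⇐ 11 + 16 (key step): C4–C5 and C1–C2 ([3+3], ring A), then C6–C11 (ring B, spiro centre), form in one flask from an acyclic trichloride and an acetone α,α′-dianion equivalent.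
- Enabling feature: spiro C6 carries two CH2 groups (C1, C5) and faces C3 across ring A, while ring B holds the bromonium/olefin retron C10(Br)–C11Me2 / C7=C14H2. With C6–C11 opened, C6=C7 makes C1 and C5 the CH2 termini of allyl cations whose charge rests on tertiary C7, and C2–C3–C4 is acetone.
- Ring order: A, then B. C10 comes from a catalytic enantioselective bromochlorination of prenol and is relayed through an enantiopure bromonium ion.

Key step: step 10

Remark: chamigrene numbering is used (ring A: C1H2, C2, C3 bearing C15, C4H2, C5H2; C6 spiro; ring B: C7=C14H2, C8, C9, C10–Br, C11 bearing C12/C13). The ligand enantiomer in step 1 is the one that gives (S)-2.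

Step 1
Reactants: 1 3-methylbut-2-en-1-ol (prenol)
Product: 2 (2S)-2-bromo-3-chloro-3-methylbutan-1-ol
Conditions: NBS, ClTi(OiPr)3, chiral tridentate Schiff-base ligand (20 mol %), hexanes, −20 °C
Reagents that add atoms: N-bromosuccinimide O=C1CCC(=O)N1Br; chlorotitanium triisopropoxide CC(C)O[Ti](Cl)(OC(C)C)OC(C)C
Why: Catalytic enantioselective bromochlorination of an allylic alcohol: the Ti-bound substrate takes up Br+ and titanium delivers chloride anti to the distal tertiary carbon (also the Markovnikov site), so the ligand sets the C–Br centre (future C10) as S.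

Step 2
Reactants: 2 (2S)-2-bromo-3-chloro-3-methylbutan-1-ol
Product: 3 (2S)-2-bromo-3-chloro-3-methylbutyl trifluoromethanesulfonate
Conditions: Tf2O, 2,6-lutidine, CH2Cl2, −78 °C
Reagents that add atoms: triflic anhydride O=S(=O)(OS(=O)(=O)C(F)(F)F)C(F)(F)F
Why: O-sulfonylation of a primary alcohol with a hindered base at low temperature leaves the stereocentre and both halides untouched and gives an electrophile reactive enough for displacement at −78 °C.

Step 3
Reactants: 3 (2S)-2-bromo-3-chloro-3-methylbutyl trifluoromethanesulfonate; 4 acetone N,N-dimethylhydrazone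
Product: 6 (5S)-5-bromo-6-chloro-6-methylheptan-2-one N,N-dimethylhydrazone, via lithiated hydrazone 5 (not isolated)
Conditions: 4, n-BuLi, THF, −78 → 0 °C; then 3, −78 °C
Reagents that add atoms: none
Why: SN2 alkylation of a lithiated dimethylhydrazone by a primary triflate should outrun E2 or halophilic attack on the bromochloride at −78 °C, and the product has no acidic C–H that could close a cyclopropane onto the C–Br carbon.

Step 4
Reactants: 6 (5S)-5-bromo-6-chloro-6-methylheptan-2-one N,N-dimethylhydrazone
Product: 7 (5S)-5-bromo-6-chloro-6-methylheptan-2-one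
Conditions: sat. aq. oxalic acid, Et2O, 23 °C
Reagents that add atoms: water O
Why: Mild biphasic acid hydrolysis of a dimethylhydrazone frees the methyl ketone without base, so neither halide is eliminated.

Step 5
Reactants: 7 (5S)-5-bromo-6-chloro-6-methylheptan-2-one; 8 dimethyl malonate
Product: 9 dimethyl 2-[(5S)-5-bromo-6-chloro-6-methylheptan-2-ylidene]malonate
Conditions: TiCl4, pyridine, THF, 0 → 23 °C
Reagents that add atoms: none
Why: The TiCl4/pyridine Knoevenagel condensation works on methyl ketones and gives a tetrasubstituted alkene with two identical ester arms, so no E/Z issue arises; any reversible chloride ionisation returns the same bromochloride.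

Step 6
Reactants: 9 dimethyl 2-[(5S)-5-bromo-6-chloro-6-methylheptan-2-ylidene]malonate
Product: 10 2-[(5S)-5-bromo-6-chloro-6-methylheptan-2-ylidene]propane-1,3-diol
Conditions: DIBAL-H (5 equiv), CH2Cl2, −78 → 0 °C; Rochelle salt
Reagents that add atoms: none
Why: DIBAL-H reduces both conjugated esters 1,2 to the 2-alkylidene-1,3-diol and does not touch unactivated alkyl halides at this temperature.

Step 7
Reactants: 10 2-[(5S)-5-bromo-6-chloro-6-methylheptan-2-ylidene]propane-1,3-diol
Product: 11 (6S)-6-bromo-1,7-dichloro-2-(chloromethyl)-3,7-dimethyloct-2-ene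
Conditions: NCS, Me2S, CH2Cl2, −30 → 0 °C
Reagents that add atoms: N-chlorosuccinimide O=C1CCC(=O)N1Cl
Why: Corey–Kim chlorination converts primary allylic alcohols into the unrearranged allylic chlorides under neutral conditions.

Step 8
Reactants: 12 (trimethylsilyl)methylmagnesium chloride; 13 acetic anhydride
Product: 14 1-(trimethylsilyl)propan-2-one
Conditions: inverse addition of 12 to 13, Et2O, −78 °C; aq. NH4Cl
Reagents that add atoms: none
Why: Acylation of a Grignard reagent by excess anhydride at low temperature stops at the ketone because the tetrahedral adduct survives until the quench.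

Step 9
Reactants: 14 1-(trimethylsilyl)propan-2-one
Product: 16 tert-butyldimethyl{[3-(trimethylsilyl)prop-1-en-2-yl]oxy}silane, via kinetic lithium enolate 15 (not isolated)
Conditions: LDA, THF, −78 °C; TBSOTf, −78 → 0 °C
Reagents that add atoms: tert-butyldimethylsilyl triflate CC(C)(C)[Si](C)(C)OS(=O)(=O)C(F)(F)F
Why: Kinetic deprotonation at the unhindered CH3 followed by O-silylation gives the 2-siloxyallylsilane, a silyl enol ether and an allylsilane in one C3 unit.

Step 10
Reactants: 11 (6S)-6-bromo-1,7-dichloro-2-(chloromethyl)-3,7-dimethyloct-2-ene; 16 tert-butyldimethyl{[3-(trimethylsilyl)prop-1-en-2-yl]oxy}silane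
Product: 19 (8S)-8-bromo-7,7-dimethyl-11-methylidenespiro[5.5]undecan-3-one, via enol ether allyl chloride 17 (not isolated), via alkylidenecyclohexanone 18 (not isolated)
Conditions: 16 (1.1 equiv), 2,6-di-tert-butylpyridine (3.5 equiv), (CF3)2CHOH (0.02 M), 0 → 23 °C, then 40 °C until 18 is consumed
Reagents that add atoms: none
Why: Proposed new method: the ionising, non-nucleophilic solvent heterolyses the three C–Cl bonds of 11 in the order of their SN1 reactivity: each primary allylic chloride gives an allyl cation that shares its charge with tertiary C7 and is captured at its CH2 terminus, first intermolecularly by the =CH2 carbon of 16 (C5–C4, loss of Me3SiCl regenerating a silyl enol ether, 17), then intramolecularly (C1–C2, loss of TBSCl giving 18), and only then does the slower, bromine-assisted ionisation of the tertiary chloride give the enantiopure bromonium ion that the now tetra-alkylated C6=C7 alkene attacks at C11. The closest known reaction types are the Lewis-acid-free solvolytic alkylation of silyl enol ethers and allylsilanes by SN1-active chlorides in fluorinated alcohols, the use of 2-siloxyallylsilanes as acetone α,α′-dianion equivalents, and the stereospecific bromonium/polyene cyclisation of enantioenriched vicinal bromochlorides in hexafluoroisopropanol. Ring A closes by a chair-like 6-(enol-endo) attack on allyl terminus C1 that leaves C6=C7 exocyclic, and ring B by a chair 6-endo cation–olefin closure with anti opening of the bromonium ion at C11, ended by loss of a proton from the C14 methyl group. The only stereocentre, C10, keeps its C–Br bond throughout, so its S configuration is carried over from 2 (Br equatorial in the chair); C6 is not yet stereogenic because ring A of 19 is symmetric, which also makes the E/Z mixture of 17 irrelevant. The step needs CH2- over C7-capture of the allyl cations (secured by the fully substituted C7, as in prenylations), ring A before ring B (secured by the rate gap between allylic and β-bromo tertiary chloride and by the deactivation of C6=C7 while it still bears CH2Cl), enol ether over solvent capture (secured by the very low nucleophilicity of the solvent) and exocyclic proton loss (three accessible methyl protons against one axial C8–H beside the new quaternary centre).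

Step 11
Reactants: 19 (8S)-8-bromo-7,7-dimethyl-11-methylidenespiro[5.5]undecan-3-one
Product: 20 (6R,10S)-10-bromo-3-(trimethylsilyloxy)-15-norchamigra-2,7(14)-diene
Conditions: TMSI, (Me3Si)2NH, CH2Cl2, −20 → 23 °C (equilibrating)
Reagents that add atoms: iodotrimethylsilane C[Si](C)(C)I
Why: Thermodynamic silyl enol ether formation: C7 is axial on ring A and its =CH2 eclipses C1 (the arm that is equatorial on ring B when Br is equatorial), so axial H-2 is pressed against the inner C14–H, and enolisation toward C2 removes this contact while enolisation toward C4 keeps it, which should favour the C2=C3 isomer and set C6 as R.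

Step 12
Reactants: 20 (6R,10S)-10-bromo-3-(trimethylsilyloxy)-15-norchamigra-2,7(14)-diene
Product: 22 (6R,10S)-10-bromo-15-norchamigra-2,7(14)-dien-3-yl trifluoromethanesulfonate, via regiodefined lithium enolate 21 (not isolated)
Conditions: MeLi (1.05 equiv), THF, 0 °C; PhNTf2, −78 → 0 °C
Reagents that add atoms: N-phenylbis(trifluoromethanesulfonimide) O=S(=O)(N(c1ccccc1)S(=O)(=O)C(F)(F)F)C(F)(F)F
Why: Si–Li exchange frees the enolate without proton transfer, so O-triflation keeps the C2=C3 position; the hindered equatorial secondary bromide does not exchange with MeLi.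

Step 13
Reactants: 22 (6R,10S)-10-bromo-15-norchamigra-2,7(14)-dien-3-yl trifluoromethanesulfonate
Product: 23 (6R,10S)-10-bromochamigra-2,7(14)-diene (10-bromo-β-chamigrene)
Conditions: Me2Zn, Pd(PPh3)4 (5 mol %), THF, 50 °C
Reagents that add atoms: dimethylzinc C[Zn]C
Why: Negishi coupling of an alkenyl triflate installs C15 with the alkene position retained, and Pd(PPh3)4 does not insert into an unactivated, neopentyl-type secondary bromide.

Step 14
Reactants: 23 (6R,10S)-10-bromochamigra-2,7(14)-diene
Product: 24 (2R,3S,6R,10S)-10-bromo-2,3-epoxychamigr-7(14)-ene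
Conditions: mCPBA (1.0 equiv), CH2Cl2, −10 °C
Reagents that add atoms: 3-chloroperoxybenzoic acid O=C(OO)c1cccc(Cl)c1
Why: Prilezhaev epoxidation picks the trisubstituted ring alkene over the hindered 1,1-disubstituted one, and because axial C7 with its methylene covers the lower face of ring A the oxygen arrives on the face syn to equatorial C11, setting C2 (R) and C3 (S).

Step 15
Reactants: 24 (2R,3S,6R,10S)-10-bromo-2,3-epoxychamigr-7(14)-ene
Product: 25 (2R,3R,6R,10S)-3,10-dibromochamigr-7(14)-en-2-ol
Conditions: 48 % aq. HBr (1.2 equiv), Et2O, −20 °C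
Reagents that add atoms: hydrogen bromide Br
Why: Acid-mediated Markovnikov opening of a trisubstituted epoxide puts bromide on tertiary C3 with inversion (Br equatorial, C15 axial, C3 = R); the competing Fürst–Plattner attack at C2 would have to come from the face blocked by C14.

Step 16
Reactants: 25 (2R,3R,6R,10S)-3,10-dibromochamigr-7(14)-en-2-ol
Product: 27 (2R,3R,6R,10S)-3,10-dibromo-2-chlorochamigr-7(14)-ene, via chlorosulfite ester 26 (not isolated)
Conditions: SOCl2 (1.5 equiv), Et2O, no base, 0 → 23 °C
Reagents that add atoms: thionyl chloride O=S(Cl)Cl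
Why: Base-free collapse of a chlorosulfite (SNi) and the alternative double inversion through the neighbouring-bromine bromonium ion (classical for trans-β-bromo alcohols) both give retention at C2, while direct backside attack is blocked by C14 and chloride attack at C3 would place Br axial against C14.

**Compound list**
1 | 3-methylbut-2-en-1-ol (prenol) | CC(C)=CCO | starting material
2 | (2S)-2-bromo-3-chloro-3-methylbutan-1-ol | OC[C@H](Br)C(C)(C)Cl | intermediate
3 | (2S)-2-bromo-3-chloro-3-methylbutyl trifluoromethanesulfonate | O=S(=O)(OC[C@H](Br)C(C)(C)Cl)C(F)(F)F | intermediate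
4 | acetone N,N-dimethylhydrazone | CC(C)=NN(C)C | starting material
5 | lithiated acetone dimethylhydrazone (not isolated) | C=C(C)[N-]N(C)C.[Li+] | intermediate
6 | (5S)-5-bromo-6-chloro-6-methylheptan-2-one N,N-dimethylhydrazone (C=N isomers) | CC(CC[C@H](Br)C(C)(C)Cl)=NN(C)C | intermediate
7 | (5S)-5-bromo-6-chloro-6-methylheptan-2-one | CC(=O)CC[C@H](Br)C(C)(C)Cl | intermediate
8 | dimethyl malonate | COC(=O)CC(=O)OC | starting material
9 | dimethyl 2-[(5S)-5-bromo-6-chloro-6-methylheptan-2-ylidene]malonate | COC(=O)C(C(=O)OC)=C(C)CC[C@H](Br)C(C)(C)Cl | intermediate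
10 | 2-[(5S)-5-bromo-6-chloro-6-methylheptan-2-ylidene]propane-1,3-diol | OCC(CO)=C(C)CC[C@H](Br)C(C)(C)Cl | intermediate
11 | (6S)-6-bromo-1,7-dichloro-2-(chloromethyl)-3,7-dimethyloct-2-ene | ClCC(CCl)=C(C)CC[C@H](Br)C(C)(C)Cl | intermediate
12 | (trimethylsilyl)methylmagnesium chloride | C[Si](C)(C)C[Mg]Cl | starting material
13 | acetic anhydride | CC(=O)OC(C)=O | starting material
14 | 1-(trimethylsilyl)propan-2-one | CC(=O)C[Si](C)(C)C | intermediate
15 | kinetic lithium enolate of 14 (not isolated) | C=C([O-])C[Si](C)(C)C.[Li+] | intermediate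
16 | tert-butyldimethyl{[3-(trimethylsilyl)prop-1-en-2-yl]oxy}silane | C=C(C[Si](C)(C)C)O[Si](C)(C)C(C)(C)C | intermediate
17 | (9S)-9-bromo-10-chloro-5-(chloromethyl)-6,10-dimethyl-2-(tert-butyldimethylsilyloxy)undeca-1,5-diene, E/Z (not isolated) | ClCC(CCC(=C)O[Si](C)(C)C(C)(C)C)=C(C)CC[C@H](Br)C(C)(C)Cl | intermediate
18 | 4-[(5S)-5-bromo-6-chloro-6-methylheptan-2-ylidene]cyclohexan-1-one (not isolated) | O=C1CCC(CC1)=C(C)CC[C@H](Br)C(C)(C)Cl | intermediate
19 | (8S)-8-bromo-7,7-dimethyl-11-methylidenespiro[5.5]undecan-3-one (10S in chamigrene numbering) | C=C1CC[C@H](Br)C(C)(C)C12CCC(=O)CC2 | intermediate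
20 | (6R,10S)-10-bromo-3-(trimethylsilyloxy)-15-norchamigra-2,7(14)-diene | C=C1CC[C@H](Br)C(C)(C)[C@@]12CCC(O[Si](C)(C)C)=CC2 | intermediate
21 | lithium (6R,10S)-10-bromo-15-norchamigra-2,7(14)-dien-3-olate (not isolated) | C=C1CC[C@H](Br)C(C)(C)[C@@]12CCC([O-])=CC2.[Li+] | intermediate
22 | (6R,10S)-10-bromo-15-norchamigra-2,7(14)-dien-3-yl trifluoromethanesulfonate | C=C1CC[C@H](Br)C(C)(C)[C@@]12CCC(OS(=O)(=O)C(F)(F)F)=CC2 | intermediate
23 | (6R,10S)-10-bromochamigra-2,7(14)-diene | C=C1CC[C@H](Br)C(C)(C)[C@@]12CCC(C)=CC2 | intermediate
24 | (2R,3S,6R,10S)-10-bromo-2,3-epoxychamigr-7(14)-ene | C=C1CC[C@H](Br)C(C)(C)[C@@]12CC[C@]3(C)O[C@@H]3C2 | intermediate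
25 | (2R,3R,6R,10S)-3,10-dibromochamigr-7(14)-en-2-ol | C=C1CC[C@H](Br)C(C)(C)[C@@]12CC[C@@](C)(Br)[C@H](O)C2 | intermediate
26 | chlorosulfite ester of 25 (not isolated) | C=C1CC[C@H](Br)C(C)(C)[C@@]12CC[C@@](C)(Br)[C@H](OS(=O)Cl)C2 | intermediate
27 | (2R,3R,6R,10S)-3,10-dibromo-2-chlorochamigr-7(14)-ene | C=C1CC[C@H](Br)C(C)(C)[C@@]12CC[C@@](C)(Br)[C@H](Cl)C2 | target

**Step count**
Total step count: 16. Longest linear sequence: 14 (steps 1–7 and 10–16; steps 8–9 form the side branch to 16).

**Steps most likely to fail**

Step 10:
- What may go wrong: the order of ionisations may break down, so that ring B closes while C6 still bears a chloromethyl group. The allyl cations may also be lost by capture at C7 or by proton loss to dienes, the enol ether may be protodesilylated, or the last proton may be lost from C8.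
- Fallback, known chemistry run in separate operations from diol 10: methyl chloroformate and pyridine give the bis(methyl carbonate) F1.
- Pd(PPh3)4-catalysed double allylic alkylation of F1 with commercial di-tert-butyl 3-oxopentanedioate ([3+3] annulation under neutral conditions) gives the cyclohexanone diester F2.
- TFA, then warm toluene, removes both esters and gives 18, now isolated. A separate solvolysis of 18 in hexafluoroisopropanol with 2,6-di-tert-butylpyridine returns to the route at 19.

Step 11:
- What may go wrong: the thermodynamic bias may be too small, or equilibration incomplete. Either gives poor regioselectivity of enolisation and therefore poor control of C6.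
- Fallback, reagent control from 19: twofold IBX dehydrogenation gives the cross-conjugated spirodienone F3.
- A catalyst-controlled desymmetrising conjugate reduction (an ene-reductase of the Old Yellow Enzyme class, or CuH with a chiral bisphosphine, both known for 4,4-disubstituted cyclohexadienones) saturates C4=C5 only and gives the enone F4.
- Conjugate reduction of F4 with L-Selectride generates the C2=C3 enolate regiospecifically, and trapping with PhNTf2 returns to the route at 22.

Step 16:
- What may go wrong: ionisation at C2 may lead to a 1,2-bromine shift or to elimination, the HCl formed may add to the exocyclic alkene, or retention may be incomplete.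
- Fallback, two defined inversions from 25: Dess–Martin oxidation gives the α-bromo ketone F5.
- L-Selectride attacks F5 along the equatorial trajectory from the open face and gives the axial C2 alcohol F6.
- An Appel chlorination of F6 (PPh3, CCl4) with inversion returns to the route at 27.

Further compounds
F1 | step 10 | 2-[(5S)-5-bromo-6-chloro-6-methylheptan-2-ylidene]propane-1,3-diyl bis(methyl carbonate) | COC(=O)OCC(COC(=O)OC)=C(C)CC[C@H](Br)C(C)(C)Cl
F2 | step 10 | di-tert-butyl 5-[(5S)-5-bromo-6-chloro-6-methylheptan-2-ylidene]-2-oxocyclohexane-1,3-dicarboxylate (keto/enol, epimers) | O=C1C(C(=O)OC(C)(C)C)CC(CC1C(=O)OC(C)(C)C)=C(C)CC[C@H](Br)C(C)(C)Cl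
F3 | step 11 | (8S)-8-bromo-7,7-dimethyl-11-methylidenespiro[5.5]undeca-1,4-dien-3-one | C=C1CC[C@H](Br)C(C)(C)C12C=CC(=O)C=C2
F4 | step 11 | (6R,10S)-10-bromo-15-norchamigra-1,7(14)-dien-3-one | C=C1CC[C@H](Br)C(C)(C)[C@@]12CCC(=O)C=C2
F5 | step 16 | (3R,6R,10S)-3,10-dibromochamigr-7(14)-en-2-one | C=C1CC[C@H](Br)C(C)(C)[C@@]12CC[C@@](C)(Br)C(=O)C2
F6 | step 16 | (2S,3R,6R,10S)-3,10-dibromochamigr-7(14)-en-2-ol | C=C1CC[C@H](Br)C(C)(C)[C@@]12CC[C@@](C)(Br)[C@@H](O)C2
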